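(The numbers in the tables were generated by integration for substances that don't exist, and the scatter is random.)

In a one-step world more starting material and more heat simply mean more product, and oak, with 4.00 times the starting material of ash and a bath at 40 °C against 20 °C, looks like the easy winner.

| flask | starting material | coupling partner | free catalyst | temperature | remark | time |
|---|---|---|---|---|---|---|
| grey | 0.20 M (fed, over 12 s) | 0.24 M | 0.10 mM | 20 °C | run made earlier; the fed solution adds 0.25 times the starting volume |  |
| blue | 0.20 M (fed, over 12 s) | 0.36 M | 0.050 mM | 20 °C | run made earlier; the fed solution adds 0.25 times the starting volume |  |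
| ash | 0.20 M (fed, over 12 s) | 0.360 M | 0.10 mM | 20 °C | the fed solution adds 0.25 times the starting volume | 2.5 min |
| oak | 0.80 M | 0.360 M | 0.10 mM | 40 °C | everything together at the start, the whole solution of starting material included, so that from the start the volume is larger by 0.25 times the starting volume | 2.5 min |

| run | time / s | product / % |
|---|---|---|
| grey | 10.0 | 2.0 |
| grey | 15.0 | 3.2 |
| grey | 25.0 | 6.2 |
| grey | 30.0 | 8.0 |
| grey | 50.0 | 11.3 |
| blue | 10.0 | 0.6 |
| blue | 15.0 | 2.5 |
| blue | 25.0 | 4.0 |
| blue | 30.0 | 6.3 |
| blue | 40.0 | 8.0 |
| blue | 50.0 | 9.5 |

(readings scatter by 0.5 percentage points)

* the flask that ends with the higher amount of product, in percent of the starting material charged, or "neither" when 2 percentage points or less lies between them (ash / oak / neither)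
* final product, as a percentage of the starting material charged, in ash
* final product, as a percentage of the starting material charged, in oak

- charges are per starting volume, the dose included; the dosed solution carries all of it
- the earlier runs were read with a standard deviation of 0.5 percentage points
- the earlier runs do not show what temperature does; that part of a forecast is a guess
- percentages count the whole charge, also what has not yet gone in
- a reading or a percentage of product counts all its forms, free or not

We read the earlier runs at 30.0 s, comparing blue with grey:

product ratio, as read: 0.787

[free catalyst] ratio × [coupling partner] ratio: 0.750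

Within the scatter, this reading agrees with a rate first order in each, although the two were changed together. We take [coupling partner] as part of the rate, as an assumption that these two runs do not separate from the effect of the catalyst.

Now oak shows two numbers that seem at odds. Taking one coupling partner per product, oak has room for 0.360 M of product per starting volume, more than the 0.20 M of ash, yet its percentage room is smaller:

ash: 100%

oak: 45.0%

The percentage ceiling, the smaller charge over the charge of starting material, clears this up. In oak the coupling partner is the limiting reagent, and its larger molar room is divided by a larger charge. Our own reckoning takes 45.0% as the upper bound for oak and puts no figure on ash.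

The forecast says neither: ash 20% (15% to 25%), oak 21% (12% to 35%), with the remark “The two come out close”.

The flask gives oak: ash 35.6%, oak 40.1%, each above the forecast's range.

    crystals ⇌ product, rate k1*(cs1 - [product]) while solid is left; crystals form when [product] > cs1 (solubility = 0.140 M, k = 1.60 s⁻¹)
    starting material + free catalyst ⇌ catalyst intermediate A (K = 4.80 M⁻¹, k = 3100 M⁻¹ s⁻¹, Ea = 24.0 kJ mol⁻¹, ΔH = 19.0 kJ mol⁻¹)
    catalyst intermediate B → free catalyst + product (k = 26.0 s⁻¹, Ea = 73.0 kJ mol⁻¹)
    coupling partner + catalyst intermediate A → catalyst intermediate B (k = 140 M⁻¹ s⁻¹, Ea = 36.0 kJ mol⁻¹)
    2 free catalyst ⇌ resting dimer (K = 1.30 × 10⁵ M⁻¹, k = 510 M⁻¹ s⁻¹, Ea = 36.0 kJ mol⁻¹, ΔH = −2.00 kJ mol⁻¹)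
    (constants at 20 °C)

Oak ends at 0.891 of its ceiling with 11% of its coupling partner left, and after 25.0 min it stands at 45.0%, level with the ceiling. The neighbour flask, oak charged with 0.32 M of starting material, has 1.12 equiv of coupling partner, so its ceiling is 100%. It gives 68.2%, below that ceiling, with 32% of its starting material and 39% of its coupling partner left.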